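**Retrosynthetic overview**
1. The enal is unmasked last: target 13 ⇐ isopropenyl bis-ester 11 by allylic oxidation of the CH3 group, so the C3 oxygen is never free next to the aldehyde (no lactol).
2. 11 ⇐ diol 9 (double acylation) ⇐ aldehyde 7 by catalytic asymmetric methyl addition, which sets the side-chain (R) centre.
3. Key disconnection, C2–C3 of 7 ⇐ allenyl ether 4: a nickel-catalysed methylative cyclisation in which the O-bearing allene carbon (the future β-carbon of the enal, normally electrophilic) reacts as a nucleophilic 3-aryloxy-2-methylallyl metal, a homoenolate equivalent, with the ortho aldehyde.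
4. 4 ⇐ 4-hydroxyisophthalaldehyde 1 + propargyl bromide 2 (O-alkylation, then propargyl-to-allenyl isomerisation).
5. Ring order: the benzene ring is bought; the dihydrofuran ring is the only ring formed (step 3), with the cis C2/C3 relationship set in the same step.

In step 3 the enantiomer of the spiro phosphoramidite is chosen to give the (2R,3R) product.

**Step 1**
Reactants: 1 4-hydroxybenzene-1,3-dicarbaldehyde (4-hydroxyisophthalaldehyde); 2 propargyl bromide
Product: 3 4-(prop-2-yn-1-yloxy)benzene-1,3-dicarbaldehyde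
Conditions: K2CO3 (1.5 equiv), DMF, rt
Reagents that add atoms: propargyl bromide, C#CCBr
Why: Williamson ether synthesis; the phenoxide, acidified by two formyl groups, displaces bromide by SN2, and no stereocentre is involved.

**Step 2**
Reactants: 3 4-(prop-2-yn-1-yloxy)benzene-1,3-dicarbaldehyde
Product: 4 4-(propa-1,2-dien-1-yloxy)benzene-1,3-dicarbaldehyde
Conditions: KOtBu (0.2 equiv), THF, 0 °C to rt, 1 h; chromatography on Et3N-deactivated silica
Reagents that add atoms: none
Why: Base-catalysed propargyl-to-allenyl prototropic isomerisation, which for aryl propargyl ethers stops at the aryloxyallene; both aldehydes are non-enolisable, so there is no aldol pathway, and no stereocentre is formed.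

**Step 3 (key step)**
Reactants: 4 4-(propa-1,2-dien-1-yloxy)benzene-1,3-dicarbaldehyde; 5 dimethylzinc
Product: 7 (2R,3R)-3-hydroxy-2-(prop-1-en-2-yl)-2,3-dihydro-1-benzofuran-5-carbaldehyde (cis), via methylzinc alkoxide 6 (not isolated)
Conditions: Ni(cod)2 (10 mol %), SIPHOS-type spirobiindane phosphoramidite (12 mol %, using the enantiomer that gives the (2R,3R)-alcohol), Me2Zn (1.5 equiv), toluene/THF, 0 °C, slow addition of 4; then pH 7 aqueous buffer
Reagents that add atoms: dimethylzinc, C[Zn]C
Why: Proposed new method: zerovalent nickel couples the ortho formyl group with the O-substituted π-bond of the allene by oxidative cyclisation to an oxanickelacycle (equivalently, methyl-nickelation gives a 3-aryloxy-2-methylallyl metal that adds through its O-bearing carbon), so the normally electrophilic enol-ether carbon bonds as a nucleophile to the aldehyde carbon; this allyl metal is a homoenolate equivalent of the 2-substituted acrolein of the target (C2 is its β-carbon, the aldehyde carbon travelling as the CH3 delivered from zinc); methyl transfer from zinc and reductive elimination place CH3 on the central allene carbon; the C3–O and C2–alkenyl bonds both lie in the five-membered nickelacycle, which forces the cis relationship, and the chiral phosphoramidite selects the aldehyde face to give (2R,3R); the remote para aldehyde is spared because uncatalysed Me2Zn addition to aryl aldehydes is slow at 0 °C; the closest known reaction types are the cis-selective nickel-catalysed alkylative cyclisation of allenyl aldehydes with organozincs and the nickel/spiro-phosphoramidite enantioselective alkylative coupling of alkynes, aldehydes and Me2Zn.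

**Step 4**
Reactants: 7 (2R,3R)-3-hydroxy-2-(prop-1-en-2-yl)-2,3-dihydro-1-benzofuran-5-carbaldehyde; 5 dimethylzinc
Product: 9 (2R,3R)-5-[(1R)-1-hydroxyethyl]-2-(prop-1-en-2-yl)-2,3-dihydro-1-benzofuran-3-ol, via bis(methylzinc) dialkoxide 8 (not isolated)
Conditions: (2R)-(+)-3-exo-morpholinoisoborneol [(+)-MIB] (10 mol %), Me2Zn (4 equiv), toluene, 0 °C to rt; then pH 7 aqueous buffer
Reagents that add atoms: dimethylzinc, C[Zn]C
Why: Amino-alcohol-catalysed (ligand-accelerated) asymmetric 1,2-addition of a dialkylzinc to an aryl aldehyde; (+)-MIB directs methyl transfer to the Re face, giving the (R)-carbinol, while the C3 hydroxyl is only converted to a spectator zinc alkoxide.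

**Step 5**
Reactants: 9 (2R,3R)-5-[(1R)-1-hydroxyethyl]-2-(prop-1-en-2-yl)-2,3-dihydro-1-benzofuran-3-ol; 10 3-methylbutanoic anhydride (isovaleric anhydride)
Product: 11 (1R)-1-[(2R,3R)-3-(3-methylbutanoyloxy)-2-(prop-1-en-2-yl)-2,3-dihydro-1-benzofuran-5-yl]ethyl 3-methylbutanoate
Conditions: (iBuCO)2O (3 equiv), Et3N (4 equiv), DMAP (10 mol %), CH2Cl2, 0 °C to rt
Reagents that add atoms: 3-methylbutanoic anhydride, CC(C)CC(=O)OC(=O)CC(C)C
Why: DMAP-catalysed acylation of both secondary benzylic alcohols under basic, non-ionising conditions; only O–acyl bonds form, so all three stereocentres are retained.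

**Step 6**
Reactants: 11 (1R)-1-[(2R,3R)-3-(3-methylbutanoyloxy)-2-(prop-1-en-2-yl)-2,3-dihydro-1-benzofuran-5-yl]ethyl 3-methylbutanoate; 12 selenium dioxide
Product: 13 (1R)-1-[(2R,3R)-3-(3-methylbutanoyloxy)-2-(3-oxoprop-1-en-2-yl)-2,3-dihydro-1-benzofuran-5-yl]ethyl 3-methylbutanoate (CNP0316116.1)
Conditions: SeO2 (1.5 equiv), 1,4-dioxane, 80 °C
Reagents that add atoms: selenium dioxide, O=[Se]=O
Why: Riley allylic oxidation (ene reaction, then [2,3]-sigmatropic shift, then further oxidation of the allylic alcohol) converts the isopropenyl CH3 into CHO, as for other isopropenyl groups on a methine carbon; the CH3 reacts in preference to the hindered, O-substituted C2–H, and no stereocentre is touched.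

**Compound list**
1 | 4-hydroxybenzene-1,3-dicarbaldehyde | O=Cc1ccc(O)c(C=O)c1 | starting material
2 | propargyl bromide | C#CCBr | starting material
3 | 4-(prop-2-yn-1-yloxy)benzene-1,3-dicarbaldehyde | O=Cc1ccc(OCC#C)c(C=O)c1 | intermediate
4 | 4-(propa-1,2-dien-1-yloxy)benzene-1,3-dicarbaldehyde | O=Cc1ccc(OC=C=C)c(C=O)c1 | intermediate
5 | dimethylzinc | C[Zn]C | starting material
6 | methylzinc (2R,3R)-5-formyl-2-(prop-1-en-2-yl)-2,3-dihydro-1-benzofuran-3-olate | C=C(C)[C@H]1Oc2ccc(C=O)cc2[C@H]1O[Zn]C | intermediate (not isolated)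
7 | (2R,3R)-3-hydroxy-2-(prop-1-en-2-yl)-2,3-dihydro-1-benzofuran-5-carbaldehyde | C=C(C)[C@H]1Oc2ccc(C=O)cc2[C@H]1O | intermediate
8 | bis(methylzinc) dialkoxide of diol 9 | C=C(C)[C@H]1Oc2ccc([C@@H](C)O[Zn]C)cc2[C@H]1O[Zn]C | intermediate (not isolated)
9 | (2R,3R)-5-[(1R)-1-hydroxyethyl]-2-(prop-1-en-2-yl)-2,3-dihydro-1-benzofuran-3-ol | C=C(C)[C@H]1Oc2ccc([C@@H](C)O)cc2[C@H]1O | intermediate
10 | 3-methylbutanoic anhydride | CC(C)CC(=O)OC(=O)CC(C)C | starting material
11 | (1R)-1-[(2R,3R)-3-(3-methylbutanoyloxy)-2-(prop-1-en-2-yl)-2,3-dihydro-1-benzofuran-5-yl]ethyl 3-methylbutanoate | C=C(C)[C@H]1Oc2ccc([C@@H](C)OC(=O)CC(C)C)cc2[C@H]1OC(=O)CC(C)C | intermediate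
12 | selenium dioxide | O=[Se]=O | starting material (reagent)
13 | (1R)-1-[(2R,3R)-3-(3-methylbutanoyloxy)-2-(3-oxoprop-1-en-2-yl)-2,3-dihydro-1-benzofuran-5-yl]ethyl 3-methylbutanoate | C=C(C=O)[C@H]1Oc2ccc([C@@H](C)OC(=O)CC(C)C)cc2[C@H]1OC(=O)CC(C)C | target

**Totals**
Total steps: 6. Longest linear sequence: 6 steps (1 → 3 → 4 → 7 → 9 → 11 → 13).

**Three steps most likely to fail, with fallbacks**

Step 3 (the enantioselective nickel cyclisation is new; risks are low ee and methylation of the para aldehyde). The fallback sets out from 4 and separates ring closure from methyl delivery. A monovalent-copper-catalysed enantioselective borylative cyclisation (CuCl, chiral bisphosphine such as DTBM-SEGPHOS in the antipode giving 2R,3R, NaOtBu, B2pin2, THF) adds the boryl group to the central allene carbon. The resulting 2-borylallyl copper closes onto the ortho aldehyde to give the cis alkenylboronate (2R,3R)-3-hydroxy-2-[1-(4,4,5,5-tetramethyl-1,3,2-dioxaborolan-2-yl)ethenyl]-2,3-dihydro-1-benzofuran-5-carbaldehyde F1. Suzuki–Miyaura methylation of F1 (MeI, PdCl2(dppf), K3PO4, THF/H2O) then returns to the route at 7.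

Step 4 (the free C3 zinc alkoxide may erode catalyst control, and Me2Zn additions are slower and less selective than Et2Zn additions). The fallback sets out from 7 and sets the carbinol by ketone reduction instead of C–C addition. The C3 hydroxyl is acylated first (isovaleric anhydride, DMAP) to give (2R,3R)-5-formyl-2-(prop-1-en-2-yl)-2,3-dihydro-1-benzofuran-3-yl 3-methylbutanoate F2. Aldehyde-selective MeTi(OiPr)3 addition gives the side-chain epimer mixture (2R,3R)-5-(1-hydroxyethyl)-2-(prop-1-en-2-yl)-2,3-dihydro-1-benzofuran-3-yl 3-methylbutanoate F3. Dess–Martin oxidation gives the ketone (2R,3R)-5-acetyl-2-(prop-1-en-2-yl)-2,3-dihydro-1-benzofuran-3-yl 3-methylbutanoate F4. Noyori transfer hydrogenation (RuCl(p-cymene)[(R,R)-TsDPEN], HCO2H/Et3N) gives (2R,3R)-5-[(1R)-1-hydroxyethyl]-2-(prop-1-en-2-yl)-2,3-dihydro-1-benzofuran-3-yl 3-methylbutanoate F5, and a second acylation returns to the route at 11.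

Step 6 (hot selenous acid may ionise the 3-acyloxy group toward the benzofuran, or over-oxidise). The fallback sets out from 11 and replaces the selenium ene chemistry by halogenation and N-oxide oxidation. Ene-type allylic chlorination of the isopropenyl group (Ca(OCl)2, solid CO2, CH2Cl2/H2O, 0 °C) gives the allylic chloride (1R)-1-[(2R,3R)-2-(3-chloroprop-1-en-2-yl)-3-(3-methylbutanoyloxy)-2,3-dihydro-1-benzofuran-5-yl]ethyl 3-methylbutanoate F6. Ganem-type oxidation with Me3NO in DMSO at rt converts the CH2Cl group into the aldehyde and returns to the route at 13.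

**Further compounds**
F1 | step 3 | (2R,3R)-3-hydroxy-2-[1-(4,4,5,5-tetramethyl-1,3,2-dioxaborolan-2-yl)ethenyl]-2,3-dihydro-1-benzofuran-5-carbaldehyde | C=C(B1OC(C)(C)C(C)(C)O1)[C@H]1Oc2ccc(C=O)cc2[C@H]1O
F2 | step 4 | (2R,3R)-5-formyl-2-(prop-1-en-2-yl)-2,3-dihydro-1-benzofuran-3-yl 3-methylbutanoate | C=C(C)[C@H]1Oc2ccc(C=O)cc2[C@H]1OC(=O)CC(C)C
F3 | step 4 | (2R,3R)-5-(1-hydroxyethyl)-2-(prop-1-en-2-yl)-2,3-dihydro-1-benzofuran-3-yl 3-methylbutanoate (mixture of side-chain epimers) | C=C(C)[C@H]1Oc2ccc(C(C)O)cc2[C@H]1OC(=O)CC(C)C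
F4 | step 4 | (2R,3R)-5-acetyl-2-(prop-1-en-2-yl)-2,3-dihydro-1-benzofuran-3-yl 3-methylbutanoate | C=C(C)[C@H]1Oc2ccc(C(C)=O)cc2[C@H]1OC(=O)CC(C)C
F5 | step 4 | (2R,3R)-5-[(1R)-1-hydroxyethyl]-2-(prop-1-en-2-yl)-2,3-dihydro-1-benzofuran-3-yl 3-methylbutanoate | C=C(C)[C@H]1Oc2ccc([C@@H](C)O)cc2[C@H]1OC(=O)CC(C)C
F6 | step 6 | (1R)-1-[(2R,3R)-2-(3-chloroprop-1-en-2-yl)-3-(3-methylbutanoyloxy)-2,3-dihydro-1-benzofuran-5-yl]ethyl 3-methylbutanoate | C=C(CCl)[C@H]1Oc2ccc([C@@H](C)OC(=O)CC(C)C)cc2[C@H]1OC(=O)CC(C)C
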